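**Assumption:** compounds 1, 2, 4, 9 and 16 are treated as catalogue items. (S)-3-Hydroxy-γ-butyrolactone (4) is the inexpensive enantiomer made industrially from L-malic acid or carbohydrates. If 1 is not stocked, it is one extra step from 4-bromophenol (MOMCl, i-Pr2NEt).

## Retrosynthetic overview

1. The C8–prenyl bond is made last but one, by a Eu(III)-catalysed para-Claisen–Cope rearrangement ([3,3] then [3,3]) of the 5-O-prenyl ether of the (2S)-flavanone; MOM removal then gives the target.
2. Ring C is the only ring formed (A and B are bought as arenes). It closes by intramolecular Mitsunobu displacement (inversion) of an (R)-benzylic carbinol by the A-ring ortho-phenol.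
3. The aldol-type precursor comes from a 2,4,6-trioxygenated aryllithium (A ring) adding to an (R)-3-aryl-3-silyloxypropanal, followed by oxidation.
4. The (R)-carbinol is relayed from (S)-3-hydroxy-γ-butyrolactone: the ortho-lithiated B-ring arene opens the lactone, the lactone carbinol directs a 1,3-syn ketone reduction, and periodate then excises it.
5. The B ring comes from 4-bromophenyl MOM ether by γ-selective Suzuki coupling with prenyl-Bpin (1,1-dimethylallyl group).

Abbreviation used in names: **Ar** = 2-(methoxymethoxy)-5-(2-methylbut-3-en-2-yl)phenyl.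

## Route

**Step 1**
Reactants: 1, 1-bromo-4-(methoxymethoxy)benzene; 2, prenylboronic acid pinacol ester
Product: 3, 1-(methoxymethoxy)-4-(2-methylbut-3-en-2-yl)benzene
Conditions: Pd(OAc)2 (2 mol %), γ-selective dialkylbiarylphosphine ligand, aq. K3PO4, THF, 40 °C
Reagents that add atoms: none (the C5 unit comes from reactant 2)
Why: γ-Selective Suzuki–Miyaura allyl–aryl coupling; SE2′ transmetalation puts Pd on the tertiary carbon and reductive elimination gives the branched 1,1-dimethylallyl arene.

**Step 2**
Reactants: 3 (2.2 equiv); 4, (S)-3-hydroxy-γ-butyrolactone (1 equiv)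
Product: 5, (3S)-3,4-dihydroxy-1-Ar-butan-1-one
Conditions: n-BuLi, TMEDA, THF, 0 °C; then 4, −78 °C; aq. NH4Cl (excess 3 recovered)
Reagents that add atoms: none
Why: Directed ortho-metalation next to OMOM (para position blocked), then acylation of the aryllithium by the lactone; the first equivalent deprotonates the OH, the lithium lactolate resists a second addition, and the purchased stereocentre is not touched.

**Step 3**
Reactants: 5
Product: 6, (1R,3S)-1-Ar-butane-1,3,4-triol
Conditions: Et2BOMe (2.2 equiv), THF/MeOH 4:1, −78 °C; NaBH4; AcOH, MeOH co-evaporation; chromatography to remove the minor anti isomer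
Reagents that add atoms: none
Why: Narasaka–Prasad reduction; the boron chelate of the β-hydroxy ketone is attacked axially by hydride to give the 1,3-syn diol, so the purchased (3S) carbinol sets the new benzylic centre as (1R).

**Step 4**
Reactants: 6
Product: 7, (3R)-3-hydroxy-3-Ar-propanal
Conditions: NaIO4, THF/pH 7 buffer, 0 °C; used crude
Reagents that add atoms: none
Why: Malaprade glycol cleavage cuts only the terminal 1,2-diol (the 1,3-diol is inert), turning the lactone carbinol carbon into the aldehyde (future C4) and leaving the (R)-benzylic carbinol intact.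

**Step 5**
Reactants: 7
Product: 8, (3R)-3-Ar-3-(triethylsilyloxy)propanal
Conditions: TESCl, imidazole, CH2Cl2, 0 °C
Reagents that add atoms: chlorotriethylsilane, CC[Si](Cl)(CC)CC
Why: Silylation masks the β-hydroxyl so that the aldehyde survives organolithium addition and oxidation without retro-aldol or dehydration.

**Step 6**
Reactants: 9, phloroglucinol
Product: 10, 1,3,5-tris(oxan-2-yloxy)benzene (THP diastereomer mixture)
Conditions: DHP, PPTS, CH2Cl2, 0 °C → rt
Reagents that add atoms: 3,4-dihydro-2H-pyran, C1=COCCC1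
Why: Acid-catalysed acetalisation gives a base-stable, lithiation-directing protecting group that is more acid-labile than the aryl MOM ether.

**Step 7**
Reactants: 10 (1.4 equiv); 8
Product: 11, (3R)-3-Ar-3-(triethylsilyloxy)-1-[2,4,6-tris(oxan-2-yloxy)phenyl]propan-1-ol (mixture at C1 and THP centres)
Conditions: n-BuLi, THF, 0 °C; then 8, −78 °C
Reagents that add atoms: none
Why: Directed ortho-metalation between two OTHP groups (all three sites equivalent) gives the A-ring aryllithium, which adds 1,2 to the aldehyde; the new carbinol configuration is irrelevant because it is oxidised next.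

**Step 8**
Reactants: 11
Product: 12, (3R)-3-Ar-3-(triethylsilyloxy)-1-[2,4,6-tris(oxan-2-yloxy)phenyl]propan-1-one
Conditions: Dess–Martin periodinane, NaHCO3, CH2Cl2, rt
Reagents that add atoms: none
Why: Buffered Dess–Martin oxidation gives the aryl ketone without disturbing the silyl ether, acetals or alkene.

**Step 9**
Reactants: 12
Product: 13, (3R)-3-hydroxy-3-Ar-1-(2,4,6-trihydroxyphenyl)propan-1-one
Conditions: PPTS (cat.), MeOH, 0 °C → rt
Reagents that add atoms: none
Why: Mild acid methanolysis removes the three aryl THP acetals and the TES ether while the less labile aryl MOM ether on ring B stays, and the benzylic carbinol is not ionised.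

**Step 10**
Reactants: 13
Product: 14, (2S)-5,7-dihydroxy-2-Ar-2,3-dihydro-4H-chromen-4-one
Conditions: PPh3, DIAD, THF (0.01 M), 0 °C → rt
Reagents that add atoms: none
Why: Intramolecular Mitsunobu reaction; the benzylic oxyphosphonium is displaced SN2 (6-exo-tet) by either of the two equivalent ortho phenols, so the (R)-carbinol becomes the (2S)-flavanone by inversion; the B-ring phenol stays as MOM ether to prevent o-quinone methide formation.

**Step 11**
Reactants: 14
Product: 15, (2S)-5-hydroxy-7-(methoxymethoxy)-2-Ar-chroman-4-one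
Conditions: MOMCl (1.1 equiv), i-Pr2NEt, CH2Cl2, 0 °C
Reagents that add atoms: chloromethyl methyl ether, COCCl
Why: The non-chelated, more acidic 7-OH is alkylated selectively; the 5-OH is hydrogen-bonded to C4=O and does not react.

**Step 12**
Reactants: 15; 16, 3-methylbut-2-en-1-ol
Product: 17, (2S)-7-(methoxymethoxy)-5-[(3-methylbut-2-en-1-yl)oxy]-2-Ar-chroman-4-one
Conditions: PPh3, DIAD, THF, rt
Reagents that add atoms: none
Why: Mitsunobu O-alkylation of the chelated 5-OH by the primary allylic alcohol (SN2, no allylic transposition) under neutral conditions that do not open the flavanone ring.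

**Step 13**
Reactants: 17
Product: 18, (2S)-5-hydroxy-7-(methoxymethoxy)-8-(3-methylbut-2-en-1-yl)-2-Ar-chroman-4-one
Conditions: Eu(fod)3 (10 mol %), CHCl3, 60 °C
Reagents that add atoms: none
Why: Eu(III)-accelerated tandem aromatic Claisen ([3,3] to C6) and Cope ([3,3] to C8) rearrangement followed by tautomerisation forms the C8–prenyl bond with the linear prenyl restored; C2 is not involved.

**Step 14**
Reactants: 18
Product: 19, target, (2S)-5,7-dihydroxy-2-[2-hydroxy-5-(2-methylbut-3-en-2-yl)phenyl]-8-(3-methylbut-2-en-1-yl)chroman-4-one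
Conditions: 3 M HCl, MeOH, rt → 40 °C
Reagents that add atoms: none
Why: Acid-catalysed acetal hydrolysis removes both aryl MOM ethers; the flavanone centre is configurationally stable to mild acid (base is avoided throughout), and the conditions are kept mild to avoid prenyl–phenol cyclisation.

## Compound list

1 | 1-bromo-4-(methoxymethoxy)benzene | COCOc1ccc(Br)cc1 | starting material
2 | 4,4,5,5-tetramethyl-2-(3-methylbut-2-en-1-yl)-1,3,2-dioxaborolane (prenyl-Bpin) | CC(C)=CCB1OC(C)(C)C(C)(C)O1 | starting material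
3 | 1-(methoxymethoxy)-4-(2-methylbut-3-en-2-yl)benzene | C=CC(C)(C)c1ccc(OCOC)cc1 | intermediate
4 | (S)-3-hydroxy-γ-butyrolactone [(4S)-4-hydroxyoxolan-2-one] | O=C1C[C@H](O)CO1 | starting material (chiral)
5 | (3S)-3,4-dihydroxy-1-[2-(methoxymethoxy)-5-(2-methylbut-3-en-2-yl)phenyl]butan-1-one | C=CC(C)(C)c1ccc(OCOC)c(C(=O)C[C@H](O)CO)c1 | intermediate
6 | (1R,3S)-1-[2-(methoxymethoxy)-5-(2-methylbut-3-en-2-yl)phenyl]butane-1,3,4-triol | C=CC(C)(C)c1ccc(OCOC)c([C@H](O)C[C@H](O)CO)c1 | intermediate
7 | (3R)-3-hydroxy-3-[2-(methoxymethoxy)-5-(2-methylbut-3-en-2-yl)phenyl]propanal | C=CC(C)(C)c1ccc(OCOC)c([C@H](O)CC=O)c1 | intermediate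
8 | (3R)-3-[2-(methoxymethoxy)-5-(2-methylbut-3-en-2-yl)phenyl]-3-(triethylsilyloxy)propanal | C=CC(C)(C)c1ccc(OCOC)c([C@H](O[Si](CC)(CC)CC)CC=O)c1 | intermediate
9 | phloroglucinol (benzene-1,3,5-triol) | Oc1cc(O)cc(O)c1 | starting material
10 | 1,3,5-tris(oxan-2-yloxy)benzene | c1c(OC2CCCCO2)cc(OC2CCCCO2)cc1OC1CCCCO1 | intermediate
11 | (3R)-3-[2-(methoxymethoxy)-5-(2-methylbut-3-en-2-yl)phenyl]-3-(triethylsilyloxy)-1-[2,4,6-tris(oxan-2-yloxy)phenyl]propan-1-ol | C=CC(C)(C)c1ccc(OCOC)c([C@H](O[Si](CC)(CC)CC)CC(O)c2c(OC3CCCCO3)cc(OC3CCCCO3)cc2OC2CCCCO2)c1 | intermediate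
12 | (3R)-3-[2-(methoxymethoxy)-5-(2-methylbut-3-en-2-yl)phenyl]-3-(triethylsilyloxy)-1-[2,4,6-tris(oxan-2-yloxy)phenyl]propan-1-one | C=CC(C)(C)c1ccc(OCOC)c([C@H](O[Si](CC)(CC)CC)CC(=O)c2c(OC3CCCCO3)cc(OC3CCCCO3)cc2OC2CCCCO2)c1 | intermediate
13 | (3R)-3-hydroxy-3-[2-(methoxymethoxy)-5-(2-methylbut-3-en-2-yl)phenyl]-1-(2,4,6-trihydroxyphenyl)propan-1-one | C=CC(C)(C)c1ccc(OCOC)c([C@H](O)CC(=O)c2c(O)cc(O)cc2O)c1 | intermediate
14 | (2S)-5,7-dihydroxy-2-[2-(methoxymethoxy)-5-(2-methylbut-3-en-2-yl)phenyl]-2,3-dihydro-4H-chromen-4-one | C=CC(C)(C)c1ccc(OCOC)c([C@@H]2CC(=O)c3c(O)cc(O)cc3O2)c1 | intermediate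
15 | (2S)-5-hydroxy-7-(methoxymethoxy)-2-[2-(methoxymethoxy)-5-(2-methylbut-3-en-2-yl)phenyl]-2,3-dihydro-4H-chromen-4-one | C=CC(C)(C)c1ccc(OCOC)c([C@@H]2CC(=O)c3c(O)cc(OCOC)cc3O2)c1 | intermediate
16 | 3-methylbut-2-en-1-ol (prenyl alcohol) | CC(C)=CCO | starting material
17 | (2S)-7-(methoxymethoxy)-2-[2-(methoxymethoxy)-5-(2-methylbut-3-en-2-yl)phenyl]-5-[(3-methylbut-2-en-1-yl)oxy]-2,3-dihydro-4H-chromen-4-one | C=CC(C)(C)c1ccc(OCOC)c([C@@H]2CC(=O)c3c(OCC=C(C)C)cc(OCOC)cc3O2)c1 | intermediate
18 | (2S)-5-hydroxy-7-(methoxymethoxy)-2-[2-(methoxymethoxy)-5-(2-methylbut-3-en-2-yl)phenyl]-8-(3-methylbut-2-en-1-yl)-2,3-dihydro-4H-chromen-4-one | C=CC(C)(C)c1ccc(OCOC)c([C@@H]2CC(=O)c3c(O)cc(OCOC)c(CC=C(C)C)c3O2)c1 | intermediate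
19 | (2S)-5,7-dihydroxy-2-[2-hydroxy-5-(2-methylbut-3-en-2-yl)phenyl]-8-(3-methylbut-2-en-1-yl)-2,3-dihydro-4H-chromen-4-one | C=CC(C)(C)c1ccc(O)c([C@@H]2CC(=O)c3c(O)cc(O)c(CC=C(C)C)c3O2)c1 | target

## Summary

Total step count: 14.
Longest linear sequence: 13 steps (1 → 3 → 5 → 6 → 7 → 8 → 11 → 12 → 13 → 14 → 15 → 17 → 18 → 19); step 6 is a one-step side branch.

Three steps most likely to fail, with fallbacks:

1. **Step 10 (Mitsunobu ring closure).** The electron-rich benzylic carbinol may eliminate to the chalcone or leak through an SN1 path and erode ee. Fallback: form the C2–O1 bond intermolecularly first. Etherify the 3,4-acetonide of triol 6 with 3,5-bis(methoxymethoxy)phenol under Mitsunobu conditions, cleave the diol, oxidise to the 3-aryloxypropanoic acid, and close ring C by intramolecular Friedel–Crafts acylation (TFAA).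
2. **Step 1 (γ-selective reverse prenylation).** The α/γ ratio at a quaternary carbon may be poor. Fallback: build the 1,1-dimethylallyl group classically from methyl 2-[4-(methoxymethoxy)phenyl]acetate by double α-methylation (LDA/MeI), DIBAL-H reduction to the aldehyde and Wittig methylenation.
3. **Step 2 (aryllithium opening of the unprotected hydroxy-lactone).** Enolisation or double addition may lower the yield. Fallback: convert the same lactone into the Weinreb amide of (S)-3,4-O-isopropylidene-3,4-dihydroxybutanoic acid, acylate the aryllithium with it, then remove the acetonide to reach 5.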